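The constant you can take from these runs is how long E lives in the flask, and it has to be set against how long E has been there.

| flask | E | L | Q | remark | time |
|---|---|---|---|---|---|
| cedar | 0.027 M (fed, over 2.5 h) | 0.0297 M | 0.028 M | run made earlier; the fed solution adds 0.25 times the starting volume |  |
| birch | 0.027 M (fed, over 2.5 h) | 0.0297 M | 0.043 M | run made earlier; the fed solution adds 0.25 times the starting volume |  |
| green | 0.027 M (fed, over 2.5 h) | 0.0297 M | 0.0320 M | the fed solution adds 0.25 times the starting volume | 5.0 h |
| ochre | 0.027 M (fed, over 2.5 h) | 0.0297 M | 0.0650 M | the fed solution adds 0.25 times the starting volume | 5.0 h |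

| run | time / h | E / % | X / % |
|---|---|---|---|
| cedar | 0.250 | 9.5 | 0 |
| cedar | 0.667 | 27.0 | 0 |
| cedar | 1.50 | 57.1 | 5.8 |
| cedar | 4.00 | 80.4 | 19.2 |
| birch | 0.250 | 10.4 | 0 |
| birch | 0.667 | 25.4 | 1.5 |
| birch | 1.50 | 56.3 | 4.2 |
| birch | 4.00 | 78.5 | 19.9 |

(readings scatter by 1 percentage point)

1. part of the E that has reacted at the end, green
2. part of the E that has reacted at the end, ochre
3. what raising the concentration of Q from its lowest to its highest value here does to the part of the E that has reacted (changes below 5 percentage points count as none) (no change / it falls / it rises)

- amounts and yields of J count G too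
- charges are per starting volume, the dose included; the dosed solution carries all of it
- given per volume of solution although it is solid: G
- steps that have been proposed: E + L -> J + X; L + J <-> D; J + Q <-> Z; G <-> J
- percentages count the whole charge, also what has not yet gone in

By charge E is the limiting reagent, 0.027 M against 0.0297 M of L, so your reckoning turns on speed. Dosed steadily, E has been in the flask on average for the elapsed time less half the dosing time: 2.75 h at the 4.00 h reading and 3.75 h at 5.0 h. At that reading cedar shows 19.2% of X and birch 19.9%. Dividing that average stay by ln(1/(1 − reacted share)), with the mean of the two shares, gives 12.6 h. This is the lifetime of E at this charge of L, a pseudo-first-order reading with the dilution and the loss of L folded in as they stood in these runs.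

The stay does not depend on Q, but the lifetime may: going from cedar to birch moved X by 0.7 percentage points, against a scatter of 1 point, so these two runs can neither show nor exclude a small effect of Q. Green lies inside that range of Q, while ochre lies beyond it, so for ochre this is my bet. The stay is shorter than the lifetime, their ratio being 0.298, so I reckon 25.7% reacted in both flasks, hence no change.

The forecast says 24.5% for green and 25% for ochre, no change, holding that “Q is therefore not limiting the rate”, and both figures stand a little below mine.

Green gives 25.5% and ochre 26.0%, a difference of 0.45 points, which counts as no change.

    E + L → J + X (k = 4.20 M⁻¹ h⁻¹)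
    L + J ⇌ D, settled at all times (K = 1100 M⁻¹)
    J + Q ⇌ Z, settled at all times (K = 260 M⁻¹)
    G ⇌ J, rate k4*(cs4 - [J]) while solid is left; crystals form when [J] > cs4 (solubility = 20.0 mM, k = 18.0 h⁻¹)

Taking out the joining of J and Q to Z moves the shown readings by 0.24 of the scatter, root mean square. In the neighbour like ochre but with 0.074 M of L, scaling by L turns 12.6 h into 5.07 h. The same stay of 3.75 h then gives 52.3%, and that flask stands at 52.6%.

All runs were computed for substances that don't exist; the scatter is artificial.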